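**Retrosynthetic overview**
- The dihydropyran is made last by a one-flask [3+3] annulation: the C11 enolate carbon of 3,7-dihydroxy-2-prenyldibenzo[b,f]oxepin-10(11H)-one is alkylated by an enantiopure 2,3-epoxy C10 iodide, then the C10 carbonyl oxygen opens the epoxide 6-endo at the tertiary carbon with inversion. The epoxide is delivered pre-formed rather than by late epoxidation of a C11-neryl ketone.
- Both stereocenters come from one Sharpless epoxidation of nerol; the Z olefin is what gives the 3-OH cis to the homoprenyl chain after inversion.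
- The prenyl ketone comes from Friedel–Crafts prenylation of 3,7-dihydroxydibenzo[b,f]oxepin-10(11H)-one, which comes from demethylation, Friedel–Crafts ring closure of a diaryl ether arylacetic acid, and Ullmann coupling of 2-bromo-4-methoxyphenylacetic acid with 3-methoxyphenol.
- Ring order: two purchased benzene rings, then the oxepinone ring (C–O bond, then C-acyl closure), then the dihydropyran ring in the final step.

Assumption: the pyran is taken to arise in nature by 2,3-epoxidation of a C10 chain on C11 of the oxepinone and 6-endo attack of the C10 enol oxygen; the SMILES descriptors (2S,3S, 3-OH cis to the homoprenyl chain) are taken as correct, which requires a Z-derived (neryl) epoxide opened with inversion.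

**Route**

Step 1
Reactants: 1 2-(2-bromo-4-methoxyphenyl)acetic acid; 2 3-methoxyphenol
Product: 3 2-[4-methoxy-2-(3-methoxyphenoxy)phenyl]acetic acid
Conditions: CuCl (20 mol %), 2,2,6,6-tetramethylheptane-3,5-dione (40 mol %), Cs2CO3 (3.5 equiv), 2 (2 equiv), NMP, 120 °C; then 1 M HCl
Reagents that add atoms: none
Why: Ullmann-type diaryl ether synthesis, in which the aryl bromide of the cesium arylacetate couples with the excess phenoxide of 2; no stereocenter is involved.

Step 2
Reactants: 3 2-[4-methoxy-2-(3-methoxyphenoxy)phenyl]acetic acid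
Product: 4 3,7-dimethoxydibenzo[b,f]oxepin-10(11H)-one
Conditions: Eaton's reagent (P2O5 in MeSO3H), 40 °C
Reagents that add atoms: none
Why: Intramolecular Friedel–Crafts acylation closes the seven-membered ketone ring at the position ortho to the ether oxygen and para to OMe, the standard entry to dibenzo[b,f]oxepin-10(11H)-ones.

Step 3
Reactants: 4 3,7-dimethoxydibenzo[b,f]oxepin-10(11H)-one
Product: 5 3,7-dihydroxydibenzo[b,f]oxepin-10(11H)-one
Conditions: BBr3 (5 equiv), CH2Cl2, −78 → 23 °C; then MeOH, H2O
Reagents that add atoms: none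
Why: BBr3 ether cleavage frees both phenols before any acid-labile olefin is present, and the aryl ketone and diaryl ether tolerate it.

Step 4
Reactants: 5 3,7-dihydroxydibenzo[b,f]oxepin-10(11H)-one; 6 2-methylbut-3-en-2-ol
Product: 7 3,7-dihydroxy-2-(3-methylbut-2-en-1-yl)dibenzo[b,f]oxepin-10(11H)-one
Conditions: 6 (1.5 equiv), BF3·OEt2 (0.5 equiv), 1,4-dioxane, 23 °C, stopped at partial conversion, 5 recycled
Reagents that add atoms: none
Why: Friedel–Crafts prenylation via the dimethylallyl cation, in which the BF3-complexed ketone deactivates ring B so that attack falls on ring A ortho to the 3-OH at the open C2 (para to the ether oxygen) rather than at C4 between two oxygens.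

Step 5
Reactants: 8 nerol, (2Z)-3,7-dimethylocta-2,6-dien-1-ol
Product: 9 (2S,3R)-2,3-epoxynerol, [(2S,3R)-3-methyl-3-(4-methylpent-3-en-1-yl)oxiran-2-yl]methanol
Conditions: Ti(OiPr)4 (5 mol %), L-(+)-diethyl tartrate (7 mol %), t-BuOOH (2 equiv), 4 Å MS, CH2Cl2, −20 °C
Reagents that add atoms: tert-butyl hydroperoxide, CC(C)(C)OO
Why: Sharpless asymmetric epoxidation, in which L-(+)-tartrate selects the face that gives the (2S,3R)-epoxide (about 90–94% ee), only the allylic olefin reacts, and the Z geometry becomes the cis relationship of CH2OH and the homoprenyl chain.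

Step 6
Reactants: 9 (2S,3R)-2,3-epoxynerol
Product: 10 (2R,3R)-2-(iodomethyl)-3-methyl-3-(4-methylpent-3-en-1-yl)oxirane
Conditions: PPh3, I2, imidazole, Et2O–MeCN, 0 °C
Reagents that add atoms: iodine, I-I
Why: Appel-type (Garegg–Samuelsson) iodination replaces the primary OH by SN2 at C1 without touching the epoxide, so the spatial arrangement of 9 is kept and the C2 descriptor changes only through CIP priority.

Step 7
Reactants: 7 3,7-dihydroxy-2-(3-methylbut-2-en-1-yl)dibenzo[b,f]oxepin-10(11H)-one; 10 (2R,3R)-2-(iodomethyl)-3-methyl-3-(4-methylpent-3-en-1-yl)oxirane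
Product: 12 target CNP0185870.1 [(2S,3S)-pyrano-fused dibenzo[b,f]oxepine triol], via C11-epoxyalkyl ketone 11 (not isolated)
Conditions: LiN(SiMe3)2 (3.1 equiv), THF, −78 → −40 °C; 10 (1.2 equiv), −78 → 0 °C; NH4Cl work-up, crude 11 taken into CH2Cl2; BF3·OEt2 (0.3 equiv), −78 → −40 °C; Et3N quench
Reagents that add atoms: none
Why: Proposed new method: a one-flask [3+3] annulation of a ketone polyanion with a 2,3-epoxy-1-iodide, in which the last-formed and most basic site of the trianion (the C11 enolate carbon) is alkylated first by SN2 at CH2–I (closest precedent: Hauser-type C-alkylation of polyanions), and BF3 then activates the trisubstituted epoxide so that the C10 carbonyl oxygen attacks the tertiary carbon 6-endo with inversion and the oxocarbenium ion loses H11 to the conjugated enol ether (closest precedents: Lewis-acid 6-endo opening of trisubstituted epoxides by carbonyl oxygen and the acid cyclisation of ortho-(epoxyprenyl)phenols to 3-chromanols); the C3 carbinol keeps the configuration set in step 5, the C2 quaternary centre is set by the stereospecific inversion, and the two C11 epimers of 11 converge.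

**Compound list**

1 | 2-(2-bromo-4-methoxyphenyl)acetic acid | COc1ccc(CC(=O)O)c(Br)c1 | starting material
2 | 3-methoxyphenol | COc1cccc(O)c1 | starting material
3 | 2-[4-methoxy-2-(3-methoxyphenoxy)phenyl]acetic acid | COc1ccc(CC(=O)O)c(Oc2cccc(OC)c2)c1 | intermediate
4 | 3,7-dimethoxydibenzo[b,f]oxepin-10(11H)-one | COc1ccc2c(c1)Oc1cc(OC)ccc1C(=O)C2 | intermediate
5 | 3,7-dihydroxydibenzo[b,f]oxepin-10(11H)-one | Oc1ccc2c(c1)Oc1cc(O)ccc1C(=O)C2 | intermediate
6 | 2-methylbut-3-en-2-ol | CC(C)(O)C=C | starting material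
7 | 3,7-dihydroxy-2-(3-methylbut-2-en-1-yl)dibenzo[b,f]oxepin-10(11H)-one | CC(C)=CCc1cc2c(cc1O)Oc1cc(O)ccc1C(=O)C2 | intermediate
8 | nerol, (2Z)-3,7-dimethylocta-2,6-dien-1-ol | CC(C)=CCC/C(C)=C\CO | starting material
9 | (2S,3R)-2,3-epoxynerol, [(2S,3R)-3-methyl-3-(4-methylpent-3-en-1-yl)oxiran-2-yl]methanol | OC[C@@H]1O[C@]1(C)CCC=C(C)C | intermediate
10 | (2R,3R)-2-(iodomethyl)-3-methyl-3-(4-methylpent-3-en-1-yl)oxirane | IC[C@@H]1O[C@]1(C)CCC=C(C)C | intermediate
11 | 3,7-dihydroxy-11-{[(2S,3R)-3-methyl-3-(4-methylpent-3-en-1-yl)oxiran-2-yl]methyl}-2-(3-methylbut-2-en-1-yl)dibenzo[b,f]oxepin-10(11H)-one, mixture of C11 epimers | CC(C)=CCc1cc2c(cc1O)Oc1cc(O)ccc1C(=O)C2C[C@@H]1O[C@]1(C)CCC=C(C)C | intermediate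
12 | target: (2S,3S)-3,4-dihydro-2H-pyran fused to the C10=C11 bond of dibenzo[b,f]oxepine (pyran O on C10, pyran CH2 on C11); pyran C2 bears methyl and 4-methylpent-3-en-1-yl, pyran C3 bears OH; the oxepine core carries 3-OH, 7-OH and 2-(3-methylbut-2-en-1-yl) | CC(C)=CCC[C@]1(C)OC2=C(C[C@@H]1O)c1cc(CC=C(C)C)c(O)cc1Oc1cc(O)ccc12 | target

**Step count and risks**

Total step count: 7. Longest linear sequence: 5 (steps 1, 2, 3, 4, 7); steps 5 and 6 make the side-chain partner.

The three steps most likely to fail, with fallbacks: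

Step 7 is the most exposed. The phenoxides or the enolate oxygen may be alkylated instead of C11, the β-branched iodide may react slowly or fragment, and the epoxide may open 5-exo or with partial loss of inversion. The fallback sets out from 7 and comes back at 12. Silylation (TBSCl, imidazole, DMF) gives 3,7-bis(tert-butyldimethylsilyloxy)-2-(3-methylbut-2-en-1-yl)dibenzo[b,f]oxepin-10(11H)-one F1. Its mono-enolate (LiN(SiMe3)2, 1.1 equiv, THF, −78 °C) is alkylated by 10 to the bis-silylated C11-epoxyalkyl ketone F2. BF3·OEt2 in CH2Cl2 at −78 °C closes the pyran to the 3,7-bis(tert-butyldimethylsilyl) ether of the target F3, and TBAF buffered with AcOH releases 12.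

Step 4 may give low conversion, chroman formation by acid cyclisation of the product, or attack at C4 or on ring B. The fallback sets out from 5 and comes back at 7. NBS (1.0 equiv, MeCN, 0 °C) brominates the more electron-rich ring ortho to the 3-OH to give 2-bromo-3,7-dihydroxydibenzo[b,f]oxepin-10(11H)-one F4. Stille coupling with tributyl(3-methylbut-2-en-1-yl)stannane (Pd(PPh3)4, LiCl, DMF, 90 °C) then installs the prenyl group at a position fixed by the halogen and gives 7.

Step 1 may fail because the free arylacetate can lactonise onto the aryl bromide or lose bromine under copper catalysis. The fallback sets out from 2 and comes back at 3. SNAr of 2 on commercial 1-(2-fluoro-4-methoxyphenyl)ethan-1-one (K2CO3, DMSO, 120 °C) gives 1-[4-methoxy-2-(3-methoxyphenoxy)phenyl]ethan-1-one F5. Willgerodt–Kindler reaction (S8, morpholine, 130 °C) gives 2-[4-methoxy-2-(3-methoxyphenoxy)phenyl]-1-(morpholin-4-yl)ethane-1-thione F6, and hydrolysis (KOH, aqueous EtOH, reflux; then HCl) gives 3.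

Further compounds
F1 | step 7 | 3,7-bis(tert-butyldimethylsilyloxy)-2-(3-methylbut-2-en-1-yl)dibenzo[b,f]oxepin-10(11H)-one | CC(C)=CCc1cc2c(cc1O[Si](C)(C)C(C)(C)C)Oc1cc(O[Si](C)(C)C(C)(C)C)ccc1C(=O)C2
F2 | step 7 | 3,7-bis(tert-butyldimethylsilyloxy)-11-{[(2S,3R)-3-methyl-3-(4-methylpent-3-en-1-yl)oxiran-2-yl]methyl}-2-(3-methylbut-2-en-1-yl)dibenzo[b,f]oxepin-10(11H)-one, mixture of C11 epimers | CC(C)=CCc1cc2c(cc1O[Si](C)(C)C(C)(C)C)Oc1cc(O[Si](C)(C)C(C)(C)C)ccc1C(=O)C2C[C@@H]1O[C@]1(C)CCC=C(C)C
F3 | step 7 | 3,7-bis(tert-butyldimethylsilyl) ether of the target, (2S,3S) | CC(C)=CCC[C@]1(C)OC2=C(C[C@@H]1O)c1cc(CC=C(C)C)c(O[Si](C)(C)C(C)(C)C)cc1Oc1cc(O[Si](C)(C)C(C)(C)C)ccc12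
F4 | step 4 | 2-bromo-3,7-dihydroxydibenzo[b,f]oxepin-10(11H)-one | Brc1cc2c(cc1O)Oc1cc(O)ccc1C(=O)C2
F5 | step 1 | 1-[4-methoxy-2-(3-methoxyphenoxy)phenyl]ethan-1-one | COc1ccc(C(C)=O)c(Oc2cccc(OC)c2)c1
F6 | step 1 | 2-[4-methoxy-2-(3-methoxyphenoxy)phenyl]-1-(morpholin-4-yl)ethane-1-thione | COc1ccc(CC(=S)N2CCOCC2)c(Oc2cccc(OC)c2)c1
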